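A direct plan would C-acylate 3'-acetoxy-2',4',5'-trimethoxyacetophenone A2, made by Friedel–Crafts acetylation of 2,3,6-trimethoxyphenyl acetate A4, with 2,3,4,5-tetramethoxybenzoyl chloride A3 to the 1,3-diketone A1, would close the pyranone at O1–C8a by a photocatalytic dehydrogenative C–H/O–H coupling and would then cleave the acetate. Its weakest steps would be the dehydrogenative C–O closure (no precedent on a diketone enol, either ring could be oxidised, and the diketone would bind Co(dmgH)2(py)Cl), the acetylation of A4 (its regiochemistry would hang on a para methoxy group twisted out of conjugation by two ortho neighbours) and the Claisen-type acylation to A1 (O-acylation and acetyl transfer from the aryl acetate would compete).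

The new route rests on closing the pyranone (ring C) at a carbon–carbon bond, C4–C4a, not at oxygen. It exploits that ring A has a single carbon without oxygen, C4a: in a 2,3,4,5-tetramethoxyphenyl ether only this carbon can be acylated. The phenol is first linked through O1–C2 to a ring B arylpropiolate; intramolecular Friedel–Crafts acylation of the resulting β-aryloxycinnamic acid then creates the hexasubstituted ring A and the chromone in one operation. No diketone, no oxidative C–O closure and no electrophilic substitution on a 2,3,6-trimethoxyphenyl ester occur; ring B's carbon substituent is instead placed ortho to a free phenol whose para position is blocked.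

Key step: step 7

Remark: 2-hydroxy-3,4-dimethoxybenzaldehyde is taken as a catalogue compound; the enol ether intermediates are drawn as the Z isomers expected from anti addition, their geometry is not critical because the ring closure equilibrates it, and the target has no stereocentre.

Step 1
Reactants: 1 1,2,3,4-tetramethoxybenzene
Product: 4 2,3,4,5-tetramethoxyphenol, via 2,3,4,5-tetramethoxyphenyllithium 2 (not isolated), via lithium trimethoxy(2,3,4,5-tetramethoxyphenyl)borate 3 (not isolated)
Conditions: n-BuLi (1.2 equiv), TMEDA, THF, 0 °C; B(OMe)3, −78 °C → rt; AcOH, 30% H2O2, 0 °C → rt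
Reagents that add atoms: hydrogen peroxide, OO (the phenol oxygen of 4); for the intermediates only: n-butyllithium, [Li]CCCC (Li of 2); trimethyl borate, COB(OC)OC (B(OMe)3 unit of 3)
Why: Directed ortho-metalation of the symmetrical arene (its two C–H positions are equivalent) followed by borylation and peroxide oxidation (1,2-aryl shift from boron to oxygen) should place the hydroxyl next to the four methoxy groups and leave exactly one ring C–H, the future C4a.

Step 2
Reactants: 5 2-hydroxy-3,4-dimethoxybenzaldehyde
Product: 6 2-(benzyloxy)-3,4-dimethoxybenzaldehyde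
Conditions: BnBr (1.2 equiv), K2CO3 (1.5 equiv), DMF, 60 °C
Reagents that add atoms: benzyl bromide, BrCc1ccccc1
Why: Williamson ether synthesis marks the oxygen that becomes the free 3'-OH with a benzyl ether, which should survive peracid, base, the Pd/Cu coupling and trifluoroacetic acid.

Step 3
Reactants: 6 2-(benzyloxy)-3,4-dimethoxybenzaldehyde
Product: 8 2-(benzyloxy)-3,4-dimethoxyphenol, via 2-(benzyloxy)-3,4-dimethoxyphenyl formate 7 (not isolated)
Conditions: mCPBA (1.3 equiv), CH2Cl2, 0 °C → rt; aq. NaHCO3/Na2S2O3 wash; then K2CO3 (cat.), MeOH, rt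
Reagents that add atoms: m-chloroperbenzoic acid, OOC(=O)c1cccc(Cl)c1 (the phenol oxygen)
Why: Baeyer–Villiger (Dakin-type) oxidation, in which the electron-rich aryl group with ortho and para alkoxy donors should migrate in preference to hydride; mild methanolysis of the aryl formate frees the phenol that becomes the 2'-oxygen.

Step 4
Reactants: 8 2-(benzyloxy)-3,4-dimethoxyphenol
Product: 10 3-(benzyloxy)-1-iodo-2,4,5-trimethoxybenzene, via 2-(benzyloxy)-6-iodo-3,4-dimethoxyphenol 9 (not isolated)
Conditions: NIS (1.05 equiv), DMF, 0 °C → rt; then K2CO3 (3 equiv), MeI (3 equiv), rt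
Reagents that add atoms: N-iodosuccinimide, O=C1CCC(=O)N1I (the iodine atom); iodomethane, CI (the new O-methyl group)
Why: Electrophilic iodination of the free phenol should occur at C6, its only open ortho position (the para position carries a methoxy group and C5 has only one conjugated methoxy donor), and Williamson methylation of the iodophenoxide in the same pot completes the ring B pattern with iodine at the future C1'.

Step 5
Reactants: 10 3-(benzyloxy)-1-iodo-2,4,5-trimethoxybenzene; 11 methyl propiolate
Product: 12 methyl 3-[3-(benzyloxy)-2,4,5-trimethoxyphenyl]prop-2-ynoate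
Conditions: 11 (3 equiv), PdCl2(PPh3)2 (3 mol%), CuI (6 mol%), K2CO3 (2 equiv), THF, 65 °C
Reagents that add atoms: none
Why: Sonogashira coupling under amine-free carbonate conditions, which limit base-induced oligomerisation of the propiolate, should attach the three carbons that become C2, C3 and C4.

Step 6
Reactants: 4 2,3,4,5-tetramethoxyphenol; 12 methyl 3-[3-(benzyloxy)-2,4,5-trimethoxyphenyl]prop-2-ynoate
Product: 14 (2Z)-3-[3-(benzyloxy)-2,4,5-trimethoxyphenyl]-3-(2,3,4,5-tetramethoxyphenoxy)prop-2-enoic acid, via methyl β-aryloxycinnamate 13 (not isolated)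
Conditions: 4 (1.2 equiv), K2CO3 (0.5 equiv), DMSO, 70 °C; then LiOH (3 equiv), H2O, 50 °C; cold aq. HCl to pH 2–3
Reagents that add atoms: lithium hydroxide, [Li+].[OH-] (the hydroxyl oxygen of the carboxylic acid)
Why: Base-mediated oxa-Michael addition of the phenoxide of 4 to the β-carbon of the aryl ynoate (first stage of the Ruhemann flavone synthesis) should form O1–C2 by anti addition to give the Z enol ether, and the hindered, donor-substituted β-carbon lets hydroxide attack the ester carbonyl (saponification) instead of displacing the aryloxide.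

Step 7
Reactants: 14 (2Z)-3-[3-(benzyloxy)-2,4,5-trimethoxyphenyl]-3-(2,3,4,5-tetramethoxyphenoxy)prop-2-enoic acid
Product: 16 3'-(benzyloxy)-5,6,7,8,2',4',5'-heptamethoxyflavone, via mixed trifluoroacetic anhydride 15 (not isolated)
Conditions: TFAA (3 equiv), CH2Cl2/TFA 5:1, 0 °C → rt; aq. NaHCO3
Reagents that add atoms: none
Why: TFAA converts 14 into the mixed anhydride 15, which ionises in TFA to an acylium ion stabilised by the β-aryloxy oxygen (ketene–oxocarbenium resonance form) and attacks C6 of the tetramethoxyphenoxy ring in an intramolecular Friedel–Crafts acylation that forms C4–C4a, loss of a proton then giving the aromatic 4-pyranone. The closest known reaction type is the second stage of the Ruhemann flavone synthesis, the acid-promoted cyclisation of β-aryloxycinnamic acids. The pyranone is closed as a six-membered ring by electrophilic aromatic substitution (6-endo with respect to the arene carbon), and no stereocentre is created. The step needs site selectivity on ring A and selectivity between rings A and B: the phenoxy ring of 15 has a single C–H, ortho to the ether oxygen and to one methoxy group and para to another, so only one chromone can form, whereas attack on C6' of ring B would need a strained five-membered indenone closure from the E isomer onto a carbon that the acrylate substituent deactivates. Any E isomer should be funnelled into product because rotation about C2–C3 is free in the oxocarbenium form of the acylium ion. The benzyl ether and the methyl ethers, the peri 5-OMe included, should survive TFA at room temperature because no Lewis acid capable of chelation-assisted demethylation is present.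

Step 8
Reactants: 16 3'-(benzyloxy)-5,6,7,8,2',4',5'-heptamethoxyflavone
Product: 17 Agehoustin C (3'-hydroxy-5,6,7,8,2',4',5'-heptamethoxyflavone)
Conditions: H2 (1 atm), 10% Pd/C, EtOAc/MeOH 1:1, rt
Reagents that add atoms: none
Why: Hydrogenolysis of the benzyl ether over Pd/C should free the 3'-hydroxyl, while the C2=C3 bond, which is part of an aromatic 4-pyranone, and the methyl ethers are not reduced under these mild conditions.

Compound list

1 | 1,2,3,4-tetramethoxybenzene | COc1ccc(OC)c(OC)c1OC | starting material
2 | 2,3,4,5-tetramethoxyphenyllithium | [Li]c1cc(OC)c(OC)c(OC)c1OC | intermediate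
3 | lithium trimethoxy(2,3,4,5-tetramethoxyphenyl)borate | [Li+].CO[B-](OC)(OC)c1cc(OC)c(OC)c(OC)c1OC | intermediate
4 | 2,3,4,5-tetramethoxyphenol | COc1cc(O)c(OC)c(OC)c1OC | intermediate
5 | 2-hydroxy-3,4-dimethoxybenzaldehyde | COc1ccc(C=O)c(O)c1OC | starting material
6 | 2-(benzyloxy)-3,4-dimethoxybenzaldehyde | COc1ccc(C=O)c(OCc2ccccc2)c1OC | intermediate
7 | 2-(benzyloxy)-3,4-dimethoxyphenyl formate | COc1ccc(OC=O)c(OCc2ccccc2)c1OC | intermediate
8 | 2-(benzyloxy)-3,4-dimethoxyphenol | COc1ccc(O)c(OCc2ccccc2)c1OC | intermediate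
9 | 2-(benzyloxy)-6-iodo-3,4-dimethoxyphenol | COc1cc(I)c(O)c(OCc2ccccc2)c1OC | intermediate
10 | 3-(benzyloxy)-1-iodo-2,4,5-trimethoxybenzene | COc1cc(I)c(OC)c(OCc2ccccc2)c1OC | intermediate
11 | methyl propiolate (methyl prop-2-ynoate) | C#CC(=O)OC | starting material
12 | methyl 3-[3-(benzyloxy)-2,4,5-trimethoxyphenyl]prop-2-ynoate | COC(=O)C#Cc1cc(OC)c(OC)c(OCc2ccccc2)c1OC | intermediate
13 | methyl (2Z)-3-[3-(benzyloxy)-2,4,5-trimethoxyphenyl]-3-(2,3,4,5-tetramethoxyphenoxy)prop-2-enoate | COC(=O)/C=C(\Oc1cc(OC)c(OC)c(OC)c1OC)c1cc(OC)c(OC)c(OCc2ccccc2)c1OC | intermediate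
14 | (2Z)-3-[3-(benzyloxy)-2,4,5-trimethoxyphenyl]-3-(2,3,4,5-tetramethoxyphenoxy)prop-2-enoic acid | OC(=O)/C=C(\Oc1cc(OC)c(OC)c(OC)c1OC)c1cc(OC)c(OC)c(OCc2ccccc2)c1OC | intermediate
15 | (2Z)-3-[3-(benzyloxy)-2,4,5-trimethoxyphenyl]-3-(2,3,4,5-tetramethoxyphenoxy)prop-2-enoic trifluoroacetic anhydride | O=C(/C=C(\Oc1cc(OC)c(OC)c(OC)c1OC)c1cc(OC)c(OC)c(OCc2ccccc2)c1OC)OC(=O)C(F)(F)F | intermediate
16 | 3'-(benzyloxy)-5,6,7,8,2',4',5'-heptamethoxyflavone, 2-[3-(benzyloxy)-2,4,5-trimethoxyphenyl]-5,6,7,8-tetramethoxy-4H-chromen-4-one | COc1cc(-c2cc(=O)c3c(OC)c(OC)c(OC)c(OC)c3o2)c(OC)c(OCc4ccccc4)c1OC | intermediate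
17 | Agehoustin C, 3'-hydroxy-5,6,7,8,2',4',5'-heptamethoxyflavone (achiral) | COc1cc(-c2cc(=O)c3c(OC)c(OC)c(OC)c(OC)c3o2)c(OC)c(O)c1OC | target

Total step count: 8. Longest linear sequence: 7 steps (steps 2 to 8, from 5).

Steps most likely to fail

Step 7. The β-aryloxy-stabilised acylium ion may be too weak an electrophile for the ring closure to go to completion, and stronger acid could cleave the benzyl ether. The fallback would bring in the ketone carbon as carbon monoxide and sets out from 4 and 10. Iodination of 4 at its only free position (NIS, MeCN, 0 °C) would give 2-iodo-3,4,5,6-tetramethoxyphenol F1. Sonogashira coupling of 10 with trimethylsilylacetylene (PdCl2(PPh3)2, CuI, Et3N, THF) would give {[3-(benzyloxy)-2,4,5-trimethoxyphenyl]ethynyl}trimethylsilane F2, and K2CO3/MeOH would give 3-(benzyloxy)-1-ethynyl-2,4,5-trimethoxybenzene F3. Carbonylative coupling of F1 with F3 (PdCl2(PPh3)2, CO 1 atm, Et2NH, 60–80 °C) would pass through 3-[3-(benzyloxy)-2,4,5-trimethoxyphenyl]-1-(2-hydroxy-3,4,5,6-tetramethoxyphenyl)prop-2-yn-1-one F4, which should cyclise in the amine medium by 6-endo closure, and comes back to the route at 16.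

Step 6. Conjugate addition of the phenoxide to the electron-rich, ortho-substituted ynoate may be slow, and transesterification of the methyl ester by the phenoxide may compete. The fallback would make the O1–C2 bond on a more electrophilic acceptor and the C2–C1' bond by cross-coupling, setting out from 4 and 10. Addition–elimination of 4 on methyl 3,3-dichloroacrylate (K2CO3, DMF, 0 °C → rt) would give methyl 3-chloro-3-(2,3,4,5-tetramethoxyphenoxy)prop-2-enoate F5. Zinc insertion into 10 (Zn dust, LiCl, THF, 50 °C) would give [3-(benzyloxy)-2,4,5-trimethoxyphenyl]zinc iodide F6. Negishi coupling of F5 with F6 (Pd(PPh3)4, THF, 50 °C) comes back at 13, which is saponified as in the second stage of step 6.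

Step 5. Base-induced oligomerisation of methyl propiolate and alkyne homocoupling may outrun the coupling of the electron-rich iodide; the same fallback would also answer a poorly selective iodination in step 4. It would build the three-carbon unit from an aldehyde, setting out from 8. Chelation-controlled ortho-formylation (MgCl2, Et3N, paraformaldehyde, MeCN, reflux) would give 3-(benzyloxy)-2-hydroxy-4,5-dimethoxybenzaldehyde F7, and methylation (MeI, K2CO3, DMF) would give 3-(benzyloxy)-2,4,5-trimethoxybenzaldehyde F8. Corey–Fuchs olefination (CBr4, PPh3, CH2Cl2, 0 °C) would give 3-(benzyloxy)-1-(2,2-dibromoethenyl)-2,4,5-trimethoxybenzene F9. Treatment with n-BuLi (2.1 equiv, THF, −78 °C) would give lithium [3-(benzyloxy)-2,4,5-trimethoxyphenyl]acetylide F10, and trapping with methyl chloroformate comes back at 12.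

Further compounds

F1 | step 7 | 2-iodo-3,4,5,6-tetramethoxyphenol | COc1c(O)c(I)c(OC)c(OC)c1OC
F2 | step 7 | {[3-(benzyloxy)-2,4,5-trimethoxyphenyl]ethynyl}trimethylsilane | COc1cc(C#C[Si](C)(C)C)c(OC)c(OCc2ccccc2)c1OC
F3 | step 7 | 3-(benzyloxy)-1-ethynyl-2,4,5-trimethoxybenzene | COc1cc(C#C)c(OC)c(OCc2ccccc2)c1OC
F4 | step 7 | 3-[3-(benzyloxy)-2,4,5-trimethoxyphenyl]-1-(2-hydroxy-3,4,5,6-tetramethoxyphenyl)prop-2-yn-1-one | COc1cc(C#CC(=O)c2c(O)c(OC)c(OC)c(OC)c2OC)c(OC)c(OCc3ccccc3)c1OC
F5 | step 6 | methyl 3-chloro-3-(2,3,4,5-tetramethoxyphenoxy)prop-2-enoate (E/Z mixture) | COC(=O)C=C(Cl)Oc1cc(OC)c(OC)c(OC)c1OC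
F6 | step 6 | [3-(benzyloxy)-2,4,5-trimethoxyphenyl]zinc iodide | COc1cc([Zn]I)c(OC)c(OCc2ccccc2)c1OC
F7 | step 5 | 3-(benzyloxy)-2-hydroxy-4,5-dimethoxybenzaldehyde | COc1cc(C=O)c(O)c(OCc2ccccc2)c1OC
F8 | step 5 | 3-(benzyloxy)-2,4,5-trimethoxybenzaldehyde | COc1cc(C=O)c(OC)c(OCc2ccccc2)c1OC
F9 | step 5 | 3-(benzyloxy)-1-(2,2-dibromoethenyl)-2,4,5-trimethoxybenzene | COc1cc(C=C(Br)Br)c(OC)c(OCc2ccccc2)c1OC
F10 | step 5 | lithium [3-(benzyloxy)-2,4,5-trimethoxyphenyl]acetylide | COc1cc(C#C[Li])c(OC)c(OCc2ccccc2)c1OC
A1 | direct plan | 1-(3-acetoxy-2,4,5-trimethoxyphenyl)-3-(2,3,4,5-tetramethoxyphenyl)propane-1,3-dione | CC(=O)Oc1c(OC)c(OC)cc(C(=O)CC(=O)c2cc(OC)c(OC)c(OC)c2OC)c1OC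
A2 | direct plan | 3'-acetoxy-2',4',5'-trimethoxyacetophenone (5-acetyl-2,3,6-trimethoxyphenyl acetate) | CC(=O)Oc1c(OC)c(OC)cc(C(C)=O)c1OC
A3 | direct plan | 2,3,4,5-tetramethoxybenzoyl chloride | O=C(Cl)c1cc(OC)c(OC)c(OC)c1OC
A4 | direct plan | 2,3,6-trimethoxyphenyl acetate | CC(=O)Oc1c(OC)c(OC)ccc1OC
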